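Each exchange turns one incoming ligand into one leaving ligand, so c(incoming ligand) + c(leaving ligand) stays at what has gone in, less what over-reaction takes.

    complex with one exchanged + incoming ligand ⇌ leaving ligand + complex with two exchanged (K1 = 0.30, k1 = 2400 /M/s)
    complex with two exchanged + incoming ligand → over-reaction product (k2 = 40 /M/s)
    starting complex + complex with one exchanged → side product (k3 = 1000 /M/s)
    starting complex + incoming ligand ⇌ leaving ligand + complex with one exchanged (K4 = 0.40, k4 = 5500 /M/s)

| setting | theta | delta | beta | eta |
|---|---|---|---|---|
| starting complex | 2.0 × 10⁻⁴ M | 2.0 × 10⁻⁴ M | 2.0 × 10⁻⁴ M (fed, over 50 s) | 2.0 × 10⁻⁴ M |
| incoming ligand | 0.300 mM | 0.300 mM (in portions, 5, over 50 s) | 0.300 mM | 0.300 mM (fed, over 50 s) |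
| leaving ligand | 0.200 mM | 0.200 mM | 0.200 mM | 0.200 mM |
| time | 80 s | 80 s | 80 s | 80 s |
| remark | everything together at the start | first portion at the start, last at 50 s | all else is in the flask from the start; the feed brings no volume worth counting | all else is in the flask from the start; the feed brings no volume worth counting |

1. the best flask by share of complex with two exchanged in complex with two exchanged plus over-reaction product; "all alike" if 1.5 percentage points covers them all (theta / delta / beta / eta / all alike)
2. share of complex with two exchanged in complex with two exchanged plus over-reaction product at the end, theta
3. share of complex with two exchanged in complex with two exchanged plus over-reaction product at the end, delta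
4. share of complex with two exchanged in complex with two exchanged plus over-reaction product at the end, beta
5. share of complex with two exchanged in complex with two exchanged plus over-reaction product at the end, eta

- percent here means starting complex units held: one side product counts as two
- run time (theta): 80 s

In theta, exchange has forward half-lives of 0.42 s and 0.96 s, against 3.5 s for complex with one exchanged going to side product and 58 s for over-reaction, so the three complexes are reckoned here as an equilibrium pool that side product drains. Each side product carries one exchange for two complexes, so the invariant puts c(incoming ligand) near 0.200 mM and its ratio to c(leaving ligand) near 0.667. Starting complex is then 75.8% of the pool, and the pool falls on a second-order curve with time constant 16.3 s. The run is 4.90 such times long.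

Over-reaction is pseudo-first-order in complex with two exchanged, so a level standing flat gives 0.640 of product per unit of complex, a share of 61.0%. A level held at its start until the last moment gives 20.9%. Theta is reckoned to lie between these extremes. The mean of the second-order curve stands 2.14 times above the end level, and so ρ = 1.37, the over-reaction product per complex with two exchanged standing at the end, with the share 1/(1 + ρ) = 42.2%. Beta, with its incoming ligand charged at the start as in theta, is placed near theta. For delta and eta, counting the time after the last ligand gives 80.6%, a figure that counts no product made before that time. This reckoning gives those two one figure.

The forecast gives 38% (30% to 47%) for theta, 63% (53% to 72%) for delta, 40% (31% to 50%) for beta and 68% (57% to 77%) for eta, and it picks eta: "Holding back the incoming ligand keeps that slice and the over-reaction small until late".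

The flasks end at 36.9% in theta, 66.2% in delta, 40.3% in beta and 63.8% in eta, so delta is best, by 2.4 percentage points over eta, against a margin of 1.5 points. In theta, side product stood at 71.3% after 40.0 s, and the end held 1.16% of over-reaction product beside 0.677% of complex with two exchanged, a ρ of 1.71 against 1.37. In delta, over-reaction product stood at 0.164% before the last portion at 50.0 s and ended at 0.457%. For the neighbour of theta charged with 7.5 × 10⁻⁴ M of incoming ligand, holding 2.14 gives ρ = 4.44, a share of 18.4%. That neighbour ends at 16.8%.

The constants come from no measurement.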